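Numbering follows the labdane skeleton (C1–C10 decalin, C11–C16 side chain, C17 on C8, C18/C19 on C4, C20 on C10). Retrosynthesis cuts the C19–O angelate, then C12–C13, C8–C17 and C9–C11, then C6–C7 of ring B (aldol), then C4–C5 of ring A.
Enabling feature: in ring A, C4 (bearing the C18 methyl and C19–O) and C5 are vicinal, C5 carries the one-carbon branch C6, and C2–C3 lie across the ring. This is the array left when the silyl ketene acetal of a δ-lactone (O, C6, C5, C10, C1, C2) shifts [3,3] onto an (E)-trisubstituted alkenyl group (C3=C4) on C2.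
Forward: propargyl alcohol gives the (E)-enal; a dienolate aldol and lactonisation give the β-keto-δ-lactone; the C7–C9 allyl arm (Stille) and C20 (cuprate) complete the lactone; ring contraction builds ring A; Wacker oxidation and aldol condensation close ring B; C9 alkylation, C17 through the enol triflate and a Negishi coupling with a (Z)-3-iodobutenoate finish the chain; angeloylation and ester release end the route.
Stereochemistry: the catalytic asymmetric aldol sets the lactone carbinol (C2); the cuprate adds anti to the alkenyl group (C10); the boat [3,3] shift relays C2 and the (E)-olefin geometry into C4 and C5; C9 is set by equilibration next to the C8 ketone; 13Z comes from the (Z)-iodoenoate with retention; the angelate geometry comes from angelic acid.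

Key step: step 10

Assumption: in step 5 the (R)-Tol-BINAP copper complex is taken as the catalyst enantiomer that delivers the (S)-carbinol; if the sense of induction is the opposite, (S)-Tol-BINAP is used and nothing else changes.

Step 1
Reactants: 1 propargyl alcohol
Product: 3 (E)-3-iodo-2-methylprop-2-en-1-ol, via alkenylalane 2 (not isolated)
Conditions: Me3Al (3 equiv), Cp2ZrCl2 (0.25 equiv), CH2Cl2, 0 °C to rt; then I2, THF, −30 °C
Reagents that add atoms: trimethylaluminium C[Al](C)C; iodine II
Why: Zirconium-catalysed syn-carboalumination of the alkyne (Negishi carboalumination) should place methyl on the internal carbon and aluminium on the terminus, and iodinolysis with retention should give the (E)-iodoalkene that later becomes C3=C4 with C18 and C19 attached.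

Step 2
Reactants: 3 (E)-3-iodo-2-methylprop-2-en-1-ol
Product: 4 (E)-tert-butyl[(3-iodo-2-methylprop-2-en-1-yl)oxy]dimethylsilane
Conditions: TBSCl, imidazole, DMF, rt
Reagents that add atoms: tert-butyldimethylsilyl chloride CC(C)(C)[Si](C)(C)Cl
Why: Imidazole-promoted silylation of a primary alcohol should proceed cleanly and gives the C19 oxygen a group that tolerates the bases, cuprate, hydrides and palladium steps that follow.

Step 3
Reactants: 4 (E)-tert-butyl[(3-iodo-2-methylprop-2-en-1-yl)oxy]dimethylsilane
Product: 6 (E)-4-(tert-butyldimethylsilyloxy)-3-methylbut-2-enal, via alkenyllithium 5 (not isolated)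
Conditions: t-BuLi (2.1 equiv), Et2O, −78 °C; then DMF, −78 to 0 °C; aq NH4Cl
Reagents that add atoms: N,N-dimethylformamide CN(C)C=O
Why: Iodine–lithium exchange proceeds with retention of olefin geometry and formylation of the alkenyllithium with DMF should give the (E)-enal whose carbonyl carbon becomes C2.

Step 4
Reactants: 7 2,2,6-trimethyl-4H-1,3-dioxin-4-one
Product: 9 2,2-dimethyl-6-methylidene-4-(trimethylsilyloxy)-6H-1,3-dioxine, via lithium dienolate 8 (not isolated)
Conditions: LiN(iPr)2, THF, −78 °C; then Me3SiCl, −78 °C to rt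
Reagents that add atoms: chlorotrimethylsilane C[Si](C)(C)Cl
Why: Kinetic γ-deprotonation of the dioxinone and O-silylation should give the silyl dienolate that serves as an acetoacetate γ-anion equivalent.

Step 5
Reactants: 6 (E)-4-(tert-butyldimethylsilyloxy)-3-methylbut-2-enal; 9 2,2-dimethyl-6-methylidene-4-(trimethylsilyloxy)-6H-1,3-dioxine
Product: 11 6-[(2S,3E)-5-(tert-butyldimethylsilyloxy)-2-hydroxy-4-methylpent-3-en-1-yl]-2,2-dimethyl-4H-1,3-dioxin-4-one, via trimethylsilyl ether 10 (not isolated)
Conditions: Cu(OTf)2 (2 mol%), (R)-Tol-BINAP (2.2 mol%), (Bu4N)Ph3SiF2 (4 mol%), THF, −78 °C; then PPTS, MeOH, 0 °C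
Reagents that add atoms: none
Why: A catalytic enantioselective vinylogous Mukaiyama aldol addition, in which the bisphosphine-bound copper dienolate adds 1,2 to one face of the enal, should set the carbinol centre (future C2, S) under catalyst control, and brief PPTS methanolysis removes only the trimethylsilyl ether.

Step 6
Reactants: 11 6-[(2S,3E)-5-(tert-butyldimethylsilyloxy)-2-hydroxy-4-methylpent-3-en-1-yl]-2,2-dimethyl-4H-1,3-dioxin-4-one
Product: 13 (S)-6-[(E)-3-(tert-butyldimethylsilyloxy)-2-methylprop-1-en-1-yl]dihydro-2H-pyran-2,4(3H)-dione, via acylketene 12 (not isolated)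
Conditions: toluene, 110 °C
Reagents that add atoms: none
Why: Thermal retro-[4+2] loss of acetone from the dioxinone gives an acylketene that the δ-hydroxyl should trap intramolecularly to close the six-membered β-keto lactone under neutral conditions, leaving the carbinol centre untouched.

Step 7
Reactants: 13 (S)-6-[(E)-3-(tert-butyldimethylsilyloxy)-2-methylprop-1-en-1-yl]dihydro-2H-pyran-2,4(3H)-dione
Product: 14 (S)-6-[(E)-3-(tert-butyldimethylsilyloxy)-2-methylprop-1-en-1-yl]-4-(trifluoromethylsulfonyloxy)-5,6-dihydro-2H-pyran-2-one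
Conditions: Tf2O, Et3N, CH2Cl2, −78 °C
Reagents that add atoms: trifluoromethanesulfonic anhydride O=S(=O)(OS(=O)(=O)C(F)(F)F)C(F)(F)F
Why: O-sulfonylation of the stable enol of the cyclic β-keto ester should give the conjugated enol triflate and so activate the future C10 for carbon–carbon coupling.

Step 8
Reactants: 14 enol triflate of the β-keto lactone; 15 allyltributylstannane
Product: 16 (S)-4-allyl-6-[(E)-3-(tert-butyldimethylsilyloxy)-2-methylprop-1-en-1-yl]-5,6-dihydro-2H-pyran-2-one
Conditions: Pd2(dba)3 (2.5 mol%), AsPh3 (20 mol%), NMP, rt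
Reagents that add atoms: none
Why: Stille coupling of the electron-poor enol triflate attaches the C9–C8–C7 allyl arm, and fast oxidative addition at rt with the weakly donating arsine should keep zerovalent palladium from ionising the allylic lactone C–O bond.

Step 9
Reactants: 16 (S)-4-allyl-6-[(E)-3-(tert-butyldimethylsilyloxy)-2-methylprop-1-en-1-yl]-5,6-dihydro-2H-pyran-2-one
Product: 18 (4S,6S)-4-allyl-4-methyl-6-[(E)-3-(tert-butyldimethylsilyloxy)-2-methylprop-1-en-1-yl]tetrahydro-2H-pyran-2-one (allyl cis to the alkenyl group), via trimethylsilyl ketene acetal 17 (not isolated)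
Conditions: Me2CuLi (2 equiv, from MeLi and CuI), Me3SiCl (4 equiv), THF, −78 to −40 °C; then aq NH4Cl, rt
Reagents that add atoms: lithium dimethylcuprate [Li+].C[Cu-]C
Why: Chlorosilane-accelerated cuprate conjugate addition to the s-trans-locked unsaturated lactone should occur axially on the half-chair anti to the pseudo-equatorial alkenyl group, so the new methyl (C20) ends trans and the allyl arm cis to that group, which sets the quaternary C10; the ketene acetal is hydrolysed on work-up.

Step 10
Reactants: 18 (4S,6S)-4-allyl-4-methyl-6-[(E)-3-(tert-butyldimethylsilyloxy)-2-methylprop-1-en-1-yl]tetrahydro-2H-pyran-2-one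
Product: 22 (1R,2S,6S)-6-allyl-2-[(tert-butyldimethylsilyloxy)methyl]-2,6-dimethylcyclohex-3-ene-1-carboxylic acid, via lithium enolate 19 (not isolated), via silyl ketene acetal 20 (not isolated), via silyl ester 21 (not isolated)
Conditions: LiN(iPr)2 (1.3 equiv), THF, −78 °C; TBSCl, DMPU, −78 °C to rt; solvent change to toluene, 110 °C (xylene, 140 °C, sealed vessel if slow); then K2CO3, MeOH–H2O, rt; citric acid to pH 4
Reagents that add atoms: none
Why: Deprotonation at C5 and O-silylation give the cyclic ketene acetal 20, in which C5=C6(OSi)–O–C2–C3=C4 is an allyl vinyl ether that undergoes a concerted suprafacial [3,3] shift (Ireland–Claisen rearrangement run as a lactone ring contraction), forming C4–C5, breaking C2–O and leaving the olefin at C2=C3. The closest known reaction type is the Ireland–Claisen ring contraction of alkenyl-substituted lactones through their silyl ketene acetals. Ring A closes as a six-membered carbocycle from the six-membered lactone because the axial alkenyl group on C2 bonds across the ring to C5 through a bicyclo[2.2.2]-like boat, the only geometry the tether allows. C5 is set because the alkenyl group can reach only the face of the ketene acetal on which it stands, the face that also carries the allyl arm of C10, so the carboxyl (C6) ends trans to that arm and cis to C20, as a trans-fused ring B requires. C4 is set by the (E)-olefin geometry within the boat, where the CH2OTBS group eclipses the carboxyl and the (Z)-methyl eclipses H5, so C19 ends cis to C6 and C20 and C18 ends on the opposite face, the C2 stereocentre being consumed in the transfer. The step needs complete enolisation at C5 (the only α-position) and a shift that outruns decay of the ketene acetal, which the thermally robust tert-butyldimethylsilyl ketene acetal, the placing of the smaller methyl group in the inside position next to C1 and the inert allyl spectator are meant to secure.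

Step 11
Reactants: 22 ring A acid
Product: 23 [(1R,2S,6S)-6-allyl-2-[(tert-butyldimethylsilyloxy)methyl]-2,6-dimethylcyclohex-3-en-1-yl]methanol
Conditions: LiAlH4, THF, 0 °C to reflux; aq NaOH work-up
Reagents that add atoms: none
Why: Hydride reduction of the carboxylic acid to the primary alcohol should proceed even at this neopentyl position at reflux, while the silyl ether and both olefins are inert.

Step 12
Reactants: 23 ring A primary alcohol
Product: 24 (1R,2S,6S)-6-allyl-2-[(tert-butyldimethylsilyloxy)methyl]-2,6-dimethylcyclohex-3-ene-1-carbaldehyde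
Conditions: Dess–Martin periodinane, NaHCO3, CH2Cl2, 0 °C to rt
Reagents that add atoms: none
Why: Dess–Martin oxidation converts the hindered primary alcohol into the C6 aldehyde under buffered, non-epimerising conditions that leave C5 intact.

Step 13
Reactants: 24 ring A aldehyde
Product: 25 (1R,2S,6R)-2-[(tert-butyldimethylsilyloxy)methyl]-2,6-dimethyl-6-(2-oxopropyl)cyclohex-3-ene-1-carbaldehyde
Conditions: PdCl2 (10 mol%), CuCl (1 equiv), O2 (1 atm), DMF–H2O (7:1), rt
Reagents that add atoms: water O
Why: Tsuji–Wacker oxidation should convert the terminal allyl group into the methyl ketone (C8 carbonyl, C7 methyl) by Markovnikov hydroxypalladation, the hindered disubstituted ring olefin reacting far more slowly and the aldehyde being tolerated.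

Step 14
Reactants: 25 keto aldehyde
Product: 27 19-(tert-butyldimethylsilyloxy)-trans-decal-2,6-dien-8-one (labdane numbering; 5α-H, 10β-methyl, C19 β), via ketol 26 (not isolated)
Conditions: KOH, MeOH, 0 °C to rt
Reagents that add atoms: none
Why: Intramolecular aldol condensation, in which only the methyl ketone enolate (C7) can reach the C6 aldehyde through a six-membered 6-(enolendo)-exo-trig closure, followed by dehydration, should give the ring B enone with the trans ring fusion carried over from C5 and C10.

Step 15
Reactants: 27 ring B enone; 28 ethyl bromoacetate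
Product: 30 ethyl 2-[19-(tert-butyldimethylsilyloxy)-8-oxo-trans-decal-2,6-dien-9-yl]acetate as C9 epimers, via lithium dienolate 29 (not isolated)
Conditions: LiN(iPr)2 (1.1 equiv), THF, −78 °C; then 28, DMPU, −78 to −20 °C
Reagents that add atoms: none
Why: Kinetic α′-deprotonation of the enone (C7 is vinylic, so C9 is the only α-methylene) and SN2 alkylation of the cross-conjugated enolate with the reactive α-bromo ester install C11 and C12, the C9 configuration (attack anti to the axial C20 is expected to favour the 9α-substituent) being corrected in step 16.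

Step 16
Reactants: 30 alkylated enone (C9 epimers)
Product: 32 ethyl 2-[19-(tert-butyldimethylsilyloxy)-8-oxo-trans-decalin-9β-yl]acetate (H9 α), via saturated keto ester epimers 31 (not isolated)
Conditions: H2 (3 atm), 10% Pd/C, EtOAc, rt; filtration; then NaOEt (0.3 equiv), EtOH, rt
Reagents that add atoms: none
Why: Heterogeneous hydrogenation saturates C2=C3 and the enone C6=C7 without touching ketone or ester, and base equilibration through the C8–C9 enolate should place the C9 substituent equatorial (β), the epimer favoured thermodynamically and by axial protonation anti to C20.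

Step 17
Reactants: 32 saturated keto ester
Product: 34 ethyl 2-[19-(tert-butyldimethylsilyloxy)-8-(trifluoromethylsulfonyloxy)-trans-decal-7-en-9β-yl]acetate, via potassium enolate 33 (not isolated)
Conditions: KN(SiMe3)2 (1.05 equiv), THF, −78 °C; then PhNTf2, −78 to 0 °C
Reagents that add atoms: N-phenylbis(trifluoromethanesulfonimide) O=S(=O)(N(c1ccccc1)S(=O)(=O)C(F)(F)F)C(F)(F)F
Why: Kinetic deprotonation at the unhindered C7 methylene rather than at the tertiary C9–H beside the quaternary centre, followed by O-triflation, should give the Δ7 enol triflate regioselectively and without epimerising C9.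

Step 18
Reactants: 34 Δ7 enol triflate
Product: 35 ethyl 2-[19-(tert-butyldimethylsilyloxy)-8-methyl-trans-decal-7-en-9β-yl]acetate
Conditions: MeZnCl (3 equiv), Pd(PPh3)4 (5 mol%), THF, 50 °C
Reagents that add atoms: methylzinc chloride C[Zn]Cl
Why: Negishi coupling of the enol triflate with the methylzinc reagent introduces C17 and fixes the C7=C8 olefin, the ester and silyl ether being tolerated.

Step 19
Reactants: 35 C17-methyl ester
Product: 36 2-[19-(tert-butyldimethylsilyloxy)-8-methyl-trans-decal-7-en-9β-yl]ethanol
Conditions: LiAlH4, Et2O, 0 °C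
Reagents that add atoms: none
Why: Hydride reduction of the ethyl ester gives the C12 primary alcohol now that no ketone remains, the silyl ether and trisubstituted olefin being inert.

Step 20
Reactants: 36 C12 alcohol
Product: 37 19-(tert-butyldimethylsilyloxy)-9β-(2-iodoethyl)-8-methyl-trans-decal-7-ene
Conditions: I2, PPh3, imidazole, CH2Cl2, 0 °C to rt
Reagents that add atoms: iodine II
Why: Appel-type iodination converts the unhindered primary alcohol into the primary iodide under near-neutral conditions that do not disturb the C7=C8 olefin.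

Step 21
Reactants: 38 but-2-ynoic acid
Product: 39 (Z)-3-iodobut-2-enoic acid
Conditions: NaI, AcOH, 110 °C
Reagents that add atoms: sodium iodide [Na+].[I-]
Why: Conjugate addition of iodide to the ynoic acid followed by anti protonation (hydroiodination) should give the (Z)-β-iodo acid, in which iodine is cis to the carboxyl.

Step 22
Reactants: 39 (Z)-3-iodobut-2-enoic acid
Product: 40 2-(trimethylsilyl)ethyl (Z)-3-iodobut-2-enoate
Conditions: 2-(trimethylsilyl)ethanol, DCC, DMAP (5 mol%), CH2Cl2, 0 °C
Reagents that add atoms: 2-(trimethylsilyl)ethanol C[Si](C)(C)CCO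
Why: Steglich esterification at 0 °C should preserve the (Z)-geometry and provides an ester that fluoride can remove at the end without base or acid.

Step 23
Reactants: 37 primary iodide; 40 2-(trimethylsilyl)ethyl (Z)-3-iodobut-2-enoate
Product: 42 2-(trimethylsilyl)ethyl 19-(tert-butyldimethylsilyloxy)labda-7,13Z-dien-15-oate, via alkylzinc iodide 41 (not isolated)
Conditions: Zn dust (activated with BrCH2CH2Br and Me3SiCl), DMA, 40 °C; then 40, Pd(PPh3)4 (5 mol%), THF, rt to 40 °C
Reagents that add atoms: none
Why: Zinc insertion into the primary iodide and Negishi sp3–sp2 coupling with the alkenyl iodide form C12–C13 with retention of olefin geometry, so C12 stays cis to C15 (13Z).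

Step 24
Reactants: 42 coupled silyl ether ester
Product: 43 2-(trimethylsilyl)ethyl 19-hydroxylabda-7,13Z-dien-15-oate
Conditions: HF·pyridine, pyridine, THF, 0 °C to rt
Reagents that add atoms: none
Why: Buffered HF·pyridine should cleave the primary tert-butyldimethylsilyl ether while leaving the 2-(trimethylsilyl)ethyl ester and both olefins untouched.

Step 25
Reactants: 43 C19 alcohol; 44 angelic acid
Product: 46 2-(trimethylsilyl)ethyl 19-angeloyloxylabda-7,13Z-dien-15-oate, via mixed anhydride 45 (not isolated)
Conditions: 44, 2,4,6-trichlorobenzoyl chloride, Et3N, toluene, rt; then 43, toluene, 80 °C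
Reagents that add atoms: none
Why: Yamaguchi-type esterification through the mixed anhydride, run without a nucleophilic amine catalyst, should acylate the neopentyl C19 hydroxyl while keeping the (Z)-geometry of the angelate.

Step 26
Reactants: 46 angelate 2-(trimethylsilyl)ethyl ester
Product: 47 (4S,5R,9S,10R)-19-[(Z)-2-methylbut-2-enoyloxy]labda-7,13Z-dien-15-oic acid (target)
Conditions: Bu4NF, THF, 0 °C to rt; then 1 M aq KHSO4, 0 °C
Reagents that add atoms: none
Why: Fluoride attack at silicon triggers β-elimination of ethylene and releases the C15 carboxylate under conditions that should not hydrolyse or isomerise the angelate or the (Z)-enoic acid.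

Compound list
1 | propargyl alcohol | C#CCO | starting material
2 | alkenylalane (dimethylaluminium alkoxide of (E)-3-(dimethylalumanyl)-2-methylprop-2-en-1-ol) | C[Al](C)OC/C(C)=C/[Al](C)C | intermediate
3 | (E)-3-iodo-2-methylprop-2-en-1-ol | OC/C(C)=C/I | intermediate
4 | (E)-tert-butyl[(3-iodo-2-methylprop-2-en-1-yl)oxy]dimethylsilane | CC(C)(C)[Si](C)(C)OC/C(C)=C/I | intermediate
5 | (E)-alkenyllithium from 4 | CC(C)(C)[Si](C)(C)OC/C(C)=C/[Li] | intermediate
6 | (E)-4-(tert-butyldimethylsilyloxy)-3-methylbut-2-enal | CC(C)(C)[Si](C)(C)OC/C(C)=C/C=O | intermediate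
7 | 2,2,6-trimethyl-4H-1,3-dioxin-4-one | CC1=CC(=O)OC(C)(C)O1 | starting material
8 | lithium dienolate of 7 | C=C1C=C(O[Li])OC(C)(C)O1 | intermediate
9 | 2,2-dimethyl-6-methylidene-4-(trimethylsilyloxy)-6H-1,3-dioxine | C=C1C=C(O[Si](C)(C)C)OC(C)(C)O1 | intermediate
10 | trimethylsilyl ether of 11 | CC1(C)OC(=O)C=C(C[C@H](O[Si](C)(C)C)/C=C(\C)CO[Si](C)(C)C(C)(C)C)O1 | intermediate
11 | 6-[(2S,3E)-5-(tert-butyldimethylsilyloxy)-2-hydroxy-4-methylpent-3-en-1-yl]-2,2-dimethyl-4H-1,3-dioxin-4-one | CC1(C)OC(=O)C=C(C[C@H](O)/C=C(\C)CO[Si](C)(C)C(C)(C)C)O1 | intermediate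
12 | acylketene from 11 ((5S,6E)-5-hydroxy-3-oxo-dienyl ketene) | O=C=CC(=O)C[C@H](O)/C=C(\C)CO[Si](C)(C)C(C)(C)C | intermediate
13 | (S)-6-[(E)-3-(tert-butyldimethylsilyloxy)-2-methylprop-1-en-1-yl]dihydro-2H-pyran-2,4(3H)-dione | O=C1CC(=O)C[C@H](O1)/C=C(\C)CO[Si](C)(C)C(C)(C)C | intermediate
14 | (S)-4-(trifluoromethylsulfonyloxy)-6-alkenyl-5,6-dihydro-2H-pyran-2-one | O=C1C=C(OS(=O)(=O)C(F)(F)F)C[C@H](O1)/C=C(\C)CO[Si](C)(C)C(C)(C)C | intermediate
15 | allyltributylstannane | C=CC[Sn](CCCC)(CCCC)CCCC | starting material
16 | (S)-4-allyl-6-[(E)-3-(tert-butyldimethylsilyloxy)-2-methylprop-1-en-1-yl]-5,6-dihydro-2H-pyran-2-one | O=C1C=C(CC=C)C[C@H](O1)/C=C(\C)CO[Si](C)(C)C(C)(C)C | intermediate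
17 | trimethylsilyl ketene acetal of 18 | C[Si](C)(C)OC1=C[C@@](C)(CC=C)C[C@H](O1)/C=C(\C)CO[Si](C)(C)C(C)(C)C | intermediate
18 | (4S,6S)-4-allyl-4-methyl-6-[(E)-3-(tert-butyldimethylsilyloxy)-2-methylprop-1-en-1-yl]tetrahydro-2H-pyran-2-one | O=C1C[C@@](C)(CC=C)C[C@H](O1)/C=C(\C)CO[Si](C)(C)C(C)(C)C | intermediate
19 | lithium enolate of 18 | [Li]OC1=C[C@@](C)(CC=C)C[C@H](O1)/C=C(\C)CO[Si](C)(C)C(C)(C)C | intermediate
20 | tert-butyldimethylsilyl ketene acetal of 18 | CC(C)(C)[Si](C)(C)OC1=C[C@@](C)(CC=C)C[C@H](O1)/C=C(\C)CO[Si](C)(C)C(C)(C)C | intermediate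
21 | tert-butyldimethylsilyl ester of 22 | CC(C)(C)[Si](C)(C)OC[C@@]1(C)C=CC[C@](C)(CC=C)[C@H]1C(=O)O[Si](C)(C)C(C)(C)C | intermediate
22 | (1R,2S,6S)-6-allyl-2-[(tert-butyldimethylsilyloxy)methyl]-2,6-dimethylcyclohex-3-ene-1-carboxylic acid (carboxyl = C6, cis to C19 and C20) | CC(C)(C)[Si](C)(C)OC[C@@]1(C)C=CC[C@](C)(CC=C)[C@H]1C(=O)O | intermediate
23 | ring A primary alcohol (C6–OH) | CC(C)(C)[Si](C)(C)OC[C@@]1(C)C=CC[C@](C)(CC=C)[C@H]1CO | intermediate
24 | ring A aldehyde (C6) | CC(C)(C)[Si](C)(C)OC[C@@]1(C)C=CC[C@](C)(CC=C)[C@H]1C=O | intermediate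
25 | keto aldehyde (2-oxopropyl arm on C10) | CC(C)(C)[Si](C)(C)OC[C@@]1(C)C=CC[C@](C)(CC(C)=O)[C@H]1C=O | intermediate
26 | ketol (6-hydroxy-8-ketone, C6 epimers) | CC(C)(C)[Si](C)(C)OC[C@@]1(C)C=CC[C@]2(C)CC(=O)CC(O)[C@@H]12 | intermediate
27 | 19-(tert-butyldimethylsilyloxy)-trans-decal-2,6-dien-8-one | CC(C)(C)[Si](C)(C)OC[C@@]1(C)C=CC[C@]2(C)CC(=O)C=C[C@@H]12 | intermediate
28 | ethyl bromoacetate | CCOC(=O)CBr | starting material
29 | lithium dienolate of 27 (C8–O, C8=C9) | CC(C)(C)[Si](C)(C)OC[C@@]1(C)C=CC[C@]2(C)C=C(O[Li])C=C[C@@H]12 | intermediate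
30 | C9-alkylated enone, C9 epimers | CC(C)(C)[Si](C)(C)OC[C@@]1(C)C=CC[C@]2(C)C(CC(=O)OCC)C(=O)C=C[C@@H]12 | intermediate
31 | saturated keto ester, C9 epimers | CC(C)(C)[Si](C)(C)OC[C@@]1(C)CCC[C@]2(C)C(CC(=O)OCC)C(=O)CC[C@@H]12 | intermediate
32 | saturated keto ester, 9β side chain | CC(C)(C)[Si](C)(C)OC[C@@]1(C)CCC[C@]2(C)[C@@H](CC(=O)OCC)C(=O)CC[C@@H]12 | intermediate
33 | potassium Δ7 enolate of 32 | CC(C)(C)[Si](C)(C)OC[C@@]1(C)CCC[C@]2(C)[C@@H](CC(=O)OCC)C(O[K])=CC[C@@H]12 | intermediate
34 | Δ7 enol triflate | CC(C)(C)[Si](C)(C)OC[C@@]1(C)CCC[C@]2(C)[C@@H](CC(=O)OCC)C(OS(=O)(=O)C(F)(F)F)=CC[C@@H]12 | intermediate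
35 | C17-methyl Δ7 ester | CC(C)(C)[Si](C)(C)OC[C@@]1(C)CCC[C@]2(C)[C@@H](CC(=O)OCC)C(C)=CC[C@@H]12 | intermediate
36 | C12 alcohol | CC(C)(C)[Si](C)(C)OC[C@@]1(C)CCC[C@]2(C)[C@@H](CCO)C(C)=CC[C@@H]12 | intermediate
37 | C12 iodide | CC(C)(C)[Si](C)(C)OC[C@@]1(C)CCC[C@]2(C)[C@@H](CCI)C(C)=CC[C@@H]12 | intermediate
38 | but-2-ynoic acid | CC#CC(=O)O | starting material
39 | (Z)-3-iodobut-2-enoic acid | C/C(I)=C/C(=O)O | intermediate
40 | 2-(trimethylsilyl)ethyl (Z)-3-iodobut-2-enoate | C/C(I)=C/C(=O)OCC[Si](C)(C)C | intermediate
41 | alkylzinc iodide from 37 | CC(C)(C)[Si](C)(C)OC[C@@]1(C)CCC[C@]2(C)[C@@H](CC[Zn]I)C(C)=CC[C@@H]12 | intermediate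
42 | 2-(trimethylsilyl)ethyl 19-(tert-butyldimethylsilyloxy)labda-7,13Z-dien-15-oate | CC(C)(C)[Si](C)(C)OC[C@@]1(C)CCC[C@]2(C)[C@@H](CC/C(C)=C\C(=O)OCC[Si](C)(C)C)C(C)=CC[C@@H]12 | intermediate
43 | 2-(trimethylsilyl)ethyl 19-hydroxylabda-7,13Z-dien-15-oate | OC[C@@]1(C)CCC[C@]2(C)[C@@H](CC/C(C)=C\C(=O)OCC[Si](C)(C)C)C(C)=CC[C@@H]12 | intermediate
44 | angelic acid ((Z)-2-methylbut-2-enoic acid) | C/C=C(/C)C(=O)O | starting material
45 | angelic 2,4,6-trichlorobenzoic mixed anhydride | C/C=C(/C)C(=O)OC(=O)c1c(Cl)cc(Cl)cc1Cl | intermediate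
46 | 2-(trimethylsilyl)ethyl 19-angeloyloxylabda-7,13Z-dien-15-oate | C/C=C(/C)C(=O)OC[C@@]1(C)CCC[C@]2(C)[C@@H](CC/C(C)=C\C(=O)OCC[Si](C)(C)C)C(C)=CC[C@@H]12 | intermediate
47 | (4S,5R,9S,10R)-19-[(Z)-2-methylbut-2-enoyloxy]labda-7,13Z-dien-15-oic acid | C/C=C(/C)C(=O)OC[C@@]1(C)CCC[C@]2(C)[C@@H](CC/C(C)=C\C(=O)O)C(C)=CC[C@@H]12 | target

Total step count: 26.
Longest linear sequence: 23 steps, from 1 to 47 through steps 1–3, 5–20 and 23–26. Step 4 and steps 21–22 prepare the two fragments that join in steps 5 and 23.

Steps most likely to fail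

Step 10 (ring contraction). The enforced boat carries allylic strain between the C18 methyl and C1 and eclipsing of that methyl with the C9 arm. The shift may therefore be slow enough for the ketene acetal to decay by silyl migration or ketene loss, and deprotonation next to the quaternary C10 may be incomplete. The fallback sets out from unsaturated lactone 16 and makes the ketene acetal by conjugate addition instead of by deprotonation. The cuprate addition of step 9 is run without aqueous quench, and the trimethylsilyl ketene acetal 17 is freed from copper salts by filtration under argon. It is then heated in xylene containing a little Et3N at 140 °C in a sealed vessel. The rearranged trimethylsilyl ester F1 is hydrolysed with aqueous citric acid in THF, and the route is rejoined at acid 22.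

Step 15 (C9 alkylation, with the equilibration of step 16). The hindered α′-enolate may undergo proton transfer or O-alkylation instead of clean C-alkylation, and the later equilibration may leave much of the 9α-epimer. The fallback sets out from enone 27 and fixes C9 by face-selective hydrogenation instead of by equilibration. The lithium dienolate 29 is added to ethyl glyoxylate at −78 °C to give the aldol adduct F2. Mesylation (MsCl, Et3N) gives the mesylate F3, and DBU eliminates it to the alkylidene dienone F4. Hydrogenation (H2, 10% Pd/C, EtOAc) then saturates all three olefins and should deliver hydrogen to C9 from the α-face, anti to the axial C20 methyl. The route is rejoined at keto ester 32.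

Step 25 (angeloylation). Acylation of the hindered axial neopentyl C19 hydroxyl may be slow, and the activated angelate may isomerise to the (E)-configured tiglate during that time. The fallback sets out from alcohol 43 and builds the (Z)-olefin on the molecule instead of transferring a preformed angeloyl group. Esterification with 2-[bis(2,2,2-trifluoroethoxy)phosphoryl]propanoic acid (DCC, DMAP) gives the phosphonopropanoate F5. Still–Gennari olefination with acetaldehyde (KN(SiMe3)2, 18-crown-6, THF, −78 °C) should then give the (Z)-2-methylbut-2-enoate, and the route is rejoined at ester 46.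

Further compounds
F1 | step 10 | trimethylsilyl ester of acid 22 | CC(C)(C)[Si](C)(C)OC[C@@]1(C)C=CC[C@](C)(CC=C)[C@H]1C(=O)O[Si](C)(C)C
F2 | step 15 | aldol adduct of enone 27 with ethyl glyoxylate (C9 and C11 epimers) | CC(C)(C)[Si](C)(C)OC[C@@]1(C)C=CC[C@]2(C)C(C(O)C(=O)OCC)C(=O)C=C[C@@H]12
F3 | step 15 | mesylate of F2 | CC(C)(C)[Si](C)(C)OC[C@@]1(C)C=CC[C@]2(C)C(C(OS(C)(=O)=O)C(=O)OCC)C(=O)C=C[C@@H]12
F4 | step 15 | 9-(ethoxycarbonylmethylidene) dienone (olefin isomers) | CC(C)(C)[Si](C)(C)OC[C@@]1(C)C=CC[C@]2(C)C(=CC(=O)OCC)C(=O)C=C[C@@H]12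
F5 | step 25 | 2-[bis(2,2,2-trifluoroethoxy)phosphoryl]propanoate of alcohol 43 | CC(C(=O)OC[C@@]1(C)CCC[C@]2(C)[C@@H](CC/C(C)=C\C(=O)OCC[Si](C)(C)C)C(C)=CC[C@@H]12)P(=O)(OCC(F)(F)F)OCC(F)(F)F
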